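**Strategy.** Ring A (C1–C5, C10; labdane numbering) is closed last, by ring-closing metathesis across C3=C4. The substrate is a cyclohexanone (ring B) that carries a C5 isopropenyl and a C10 butenyl arm trans to each other, plus the C9 side chain. This diene is stored in (+)-verbenone. The pinane cage supplies C5, directs the cuprate to one face of C10, lets the ketone enolise only towards C9, and is then cut open. The metathesis exploits that C4 is the only functionalised atom of ring A. The C3=C4 alkene keeps a vinylic methyl that is oxidised to C19, and the enoate then takes hydride at C3 and methyl at C4 anti to axial C20.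

Key step: step 7

Assumption: (1R,5R)-(+)-verbenone is taken as a purchasable chemical; it is the allylic oxidation product of (+)-α-pinene.

Step 1
Reactants: 1 (S)-(−)-citronellol
Product: 2 (S)-citronellyl tert-butyldiphenylsilyl (TBDPS) ether
Conditions: TBDPSCl, imidazole, DMF, rt
Reagents that add atoms: tert-butyl(chloro)diphenylsilane CC(C)(C)[Si](Cl)(c1ccccc1)c1ccccc1
Why: Imidazole-promoted silylation of a primary alcohol; the bulky, acid-tolerant silyl ether is chosen to outlast the later Lewis-acid, oxidation and enolate steps, and C13 is not touched.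

Step 2
Reactants: 2 (S)-citronellyl TBDPS ether
Product: 3 (4S)-6-(tert-butyldiphenylsilyloxy)-4-methylhexanoic acid
Conditions: OsO4 (1 mol %), Oxone, DMF, rt
Reagents that add atoms: potassium peroxymonosulfate (active part of Oxone) [K+].[O-]S(=O)(=O)OO
Why: Osmium-catalysed oxidative alkene cleavage with peroxymonosulfate takes the CH= carbon to the acid and releases the CMe2 end as acetone, without touching the silyl ether or C13.

Step 3
Reactants: 3 (4S)-6-(tert-butyldiphenylsilyloxy)-4-methylhexanoic acid
Product: 4 tert-butyl{[(3R)-5-iodo-3-methylpentyl]oxy}diphenylsilane (C11–C16 iodide)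
Conditions: 1,3-diiodo-5,5-dimethylhydantoin, hν (tungsten lamp), ClCH2CH2Cl, reflux
Reagents that add atoms: 1,3-diiodo-5,5-dimethylhydantoin CC1(C)N(I)C(=O)N(I)C1=O
Why: Hunsdiecker-type photochemical iododecarboxylation: the acyl hypoiodite loses CO2 and the primary radical picks up iodine, which trims the chain to C11–C15 length while C13 stays remote from the radical (only its descriptor changes).

Step 4
Reactants: 5 (1R,5R)-(+)-verbenone; 6 but-3-enylmagnesium bromide
Product: 8 4-(but-3-enyl)-4,6,6-trimethylbicyclo[3.1.1]heptan-2-one with the butenyl group anti to the CMe2 bridge, via bromomagnesium enolate 7 (not isolated)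
Conditions: CuI (10 mol %), THF, −40 to 0 °C; then H2O
Reagents that add atoms: none
Why: Copper-catalysed 1,4-addition of a Grignard reagent to a β-methyl enone; the CMe2 bridge blocks one face, so the butenyl group (C1–C3) enters anti to it and C10 is set with its methyl syn to the bridge carbon (future C4).

Step 5
Reactants: 8 butenyl pinanone; 4 side-chain iodide
Product: 10 pinanone 8 carrying the (3S)-5-(TBDPS-oxy)-3-methylpentyl chain at C3 (labdane C9), chain anti to the CMe2 bridge, via lithium enolate 9 (not isolated)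
Conditions: LDA, THF, −78 °C; then 4, DMPU, −78 °C to rt
Reagents that add atoms: none
Why: Enolate alkylation (SN2 on a primary iodide): the bridgehead α-carbon cannot enolise (Bredt's rule), so only C9 reacts, from the face opposite the bridge; this kinetic C9 configuration is corrected in step 6.

Step 6
Reactants: 10 alkylated pinanone
Product: 13 ring-B ketone, 2-[(3S)-5-(TBDPS-oxy)-3-methylpentyl]-3-(but-3-enyl)-3-methyl-4-(prop-1-en-2-yl)cyclohexanone (C9 chain β-equatorial, C10 methyl β-axial, C10 butenyl α, C5 isopropenyl equatorial, 5-H α), via iodo silyl enol ether 11 (not isolated), via isopropenyl silyl enol ether 12 (not isolated)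
Conditions: TMSI, CH2Cl2, −20 °C; DBU, rt; then K2CO3 (cat.), MeOH, rt
Reagents that add atoms: none
Why: Silylation of the ketone oxygen triggers strain-releasing heterolysis of the C7–C4 cyclobutane bond (the known iodosilane or acid opening of strained cyclobutyl ketones and nopinone-type pinanones); DBU then removes HI towards a methyl group, and carbonate in methanol frees the ketone and equilibrates C9 to the equatorial chain, while C5 and C10 keep all four of their bonds.

Step 7
Reactants: 13 ring-B ketone with isopropenyl and butenyl arms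
Product: 14 trans-fused octalone, 15-(TBDPS-oxy)-17,18-dinorlabd-3-en-8-one (4-methyl on C3=C4, 5-H α, 10-CH3 β, C9 chain β)
Conditions: Grubbs second-generation catalyst (5 mol %), CH2Cl2 (5 mM), 40 °C
Reagents that add atoms: none
Why: The ruthenium alkylidene loads on the monosubstituted butenyl terminus, then [2+2]/retro-[2+2] with the 1,1-disubstituted isopropenyl group forms C3=C4 and expels ethene, whose loss drives the reaction. The closest known reaction type is ring-closing metathesis of a mono-/gem-disubstituted 1,7-diene to a 1-methylcyclohexene. Ring A (C1, C2, C3, C4, C5, C10) closes as a six-membered carbocycle by joining two vicinal, trans-diequatorial arms of ring B, so the trans ring fusion set at C5/C10 is inherited rather than made. No stereocentre is created, and C5, C9, C10 and C13 are not touched under the neutral conditions. The step needs ring closure to win over dimerisation and alkene migration; the pre-organised vicinal arms, high dilution and the absence of any third alkene secure this. The product carries its only alkene exactly where C19 has to be oxidised and C4 later quaternised.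

Step 8
Reactants: 14 trans-octalone
Product: 15 19-hydroxy-15-(TBDPS-oxy)-17,18-dinorlabd-3-en-8-one (primary allylic alcohol on C4)
Conditions: SeO2 (30 mol %), t-BuOOH, CH2Cl2, 0 °C to rt
Reagents that add atoms: tert-butyl hydroperoxide CC(C)(C)OO
Why: Catalytic selenium dioxide allylic oxidation (ene reaction then [2,3]-shift) acts at the more substituted alkene terminus, where the methyl is the only accessible allylic C–H (the alternative is the ring-fusion methine C5–H, the same situation as in α-pinene to myrtenol).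

Step 9
Reactants: 15 allylic alcohol
Product: 16 8-oxo-15-(TBDPS-oxy)-17,18-dinorlabd-3-en-19-oic acid
Conditions: TEMPO (cat.), NaClO2, NaOCl (cat.), MeCN/phosphate buffer pH 6.7, 35 °C
Reagents that add atoms: sodium chlorite [Na+].[O-]Cl=O
Why: Oxoammonium/chlorite oxidation carries the primary allylic alcohol, and any enal already present, to the conjugated acid under buffered conditions that leave the ketone, silyl ether and C9 alone.

Step 10
Reactants: 16 enoic acid
Product: 17 2-(trimethylsilyl)ethyl 8-oxo-15-(TBDPS-oxy)-17,18-dinorlabd-3-en-19-oate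
Conditions: Me3SiCH2CH2OH, DCC, DMAP (cat.), CH2Cl2, rt
Reagents that add atoms: 2-(trimethylsilyl)ethanol C[Si](C)(C)CCO
Why: Steglich esterification; this ester is chosen because it is later removed by fluoride at silicon, far from the hindered axial C19 carbonyl.

Step 11
Reactants: 17 keto enoate
Product: 18 2-(trimethylsilyl)ethyl 15-(TBDPS-oxy)-18-norlabda-3,8(17)-dien-19-oate
Conditions: Ph3PCH3Br, KHMDS, THF, 0 °C; then 17, 0 °C to rt
Reagents that add atoms: methyltriphenylphosphonium bromide C[P+](c1ccccc1)(c1ccccc1)c1ccccc1.[Br-]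
Why: Wittig methylenation: the non-stabilised ylide takes the C8 ketone and not the ester, and pre-formed ylide without excess base limits γ-deprotonation of the enoate and keeps the equatorial C9 chain.

Step 12
Reactants: 18 dienoate
Product: 20 2-(trimethylsilyl)ethyl 15-(TBDPS-oxy)labd-8(17)-en-19-oate (4S: 4α-methyl equatorial, ester axial), via lithium ester enolate 19 (not isolated)
Conditions: L-Selectride, THF, −78 °C; then MeI, DMPU, −78 to 0 °C
Reagents that add atoms: iodomethane CI
Why: Trialkylborohydride 1,4-reduction of the enoate followed by enolate alkylation: hydride adds to C3, and iodomethane attacks the exocyclic C4 enolate from the α face because the β face is blocked by the 1,3-diaxial C20 methyl, which leaves the ester axial.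

Step 13
Reactants: 20 doubly protected labdenoate
Product: 21 15-hydroxylabd-8(17)-en-19-oic acid (imbricatolic acid)
Conditions: TBAF, THF, rt to 45 °C; then 1 M HCl
Reagents that add atoms: none
Why: Fluoride cleaves the silyl ether and triggers β-fragmentation of the trimethylsilylethyl ester (loss of ethene), so both masks fall in one operation without hydroxide attack at the hindered ester or strong acid near the exocyclic alkene.

Step 14
Reactants: 21 hydroxy acid
Product: 22 15-acetoxylabd-8(17)-en-19-oic acid (target, CNP0401865.2)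
Conditions: Ac2O, pyridine, DMAP (cat.), CH2Cl2, rt; aqueous work-up
Reagents that add atoms: acetic anhydride CC(=O)OC(C)=O
Why: Base-catalysed acetylation of the primary alcohol; any mixed anhydride formed at the hindered acid is hydrolysed on aqueous work-up.

**Compound list**

1 | (S)-(−)-citronellol | CC(C)=CCC[C@H](C)CCO | starting material
2 | (S)-citronellyl TBDPS ether | CC(C)=CCC[C@H](C)CCO[Si](C(C)(C)C)(c1ccccc1)c1ccccc1 | intermediate
3 | (4S)-6-(TBDPS-oxy)-4-methylhexanoic acid | OC(=O)CC[C@H](C)CCO[Si](C(C)(C)C)(c1ccccc1)c1ccccc1 | intermediate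
4 | (3R)-5-iodo-3-methylpentyl TBDPS ether | ICC[C@H](C)CCO[Si](C(C)(C)C)(c1ccccc1)c1ccccc1 | intermediate
5 | (1R,5R)-(+)-verbenone | CC1=CC(=O)[C@@H]2C[C@H]1C2(C)C | starting material
6 | but-3-enylmagnesium bromide | C=CCC[Mg]Br | starting material
7 | bromomagnesium enolate of 8 | C[C@@]1(CCC=C)C=C(O[Mg]Br)[C@@H]2C[C@H]1C2(C)C | intermediate
8 | 4-(but-3-enyl)-4,6,6-trimethylbicyclo[3.1.1]heptan-2-one, butenyl anti to CMe2 bridge | C[C@@]1(CCC=C)CC(=O)[C@@H]2C[C@H]1C2(C)C | intermediate
9 | lithium enolate of 8 | C[C@@]1(CCC=C)C=C(O[Li])[C@@H]2C[C@H]1C2(C)C | intermediate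
10 | C9-alkylated pinanone, chain anti to CMe2 bridge | C[C@@]1(CCC=C)[C@H](CC[C@H](C)CCO[Si](C(C)(C)C)(c3ccccc3)c3ccccc3)C(=O)[C@@H]2C[C@H]1C2(C)C | intermediate
11 | ring-opened trimethylsilyl enol ether with tertiary iodide at C4 | C[Si](C)(C)OC1=CC[C@@H](C(C)(C)I)[C@](C)(CCC=C)[C@@H]1CC[C@H](C)CCO[Si](C(C)(C)C)(c1ccccc1)c1ccccc1 | intermediate
12 | ring-opened trimethylsilyl enol ether with C5 isopropenyl | C[Si](C)(C)OC1=CC[C@@H](C(C)=C)[C@](C)(CCC=C)[C@@H]1CC[C@H](C)CCO[Si](C(C)(C)C)(c1ccccc1)c1ccccc1 | intermediate
13 | ring-B ketone with C5 isopropenyl, C10 methyl/butenyl, equatorial C9 chain | O=C1CC[C@@H](C(C)=C)[C@](C)(CCC=C)[C@H]1CC[C@H](C)CCO[Si](C(C)(C)C)(c1ccccc1)c1ccccc1 | intermediate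
14 | 15-(TBDPS-oxy)-17,18-dinorlabd-3-en-8-one | O=C1CC[C@@H]2[C@](C)(CCC=C2C)[C@H]1CC[C@H](C)CCO[Si](C(C)(C)C)(c1ccccc1)c1ccccc1 | intermediate
15 | 19-hydroxy-15-(TBDPS-oxy)-17,18-dinorlabd-3-en-8-one | O=C1CC[C@@H]2[C@](C)(CCC=C2CO)[C@H]1CC[C@H](C)CCO[Si](C(C)(C)C)(c1ccccc1)c1ccccc1 | intermediate
16 | 8-oxo-15-(TBDPS-oxy)-17,18-dinorlabd-3-en-19-oic acid | O=C1CC[C@@H]2[C@](C)(CCC=C2C(=O)O)[C@H]1CC[C@H](C)CCO[Si](C(C)(C)C)(c1ccccc1)c1ccccc1 | intermediate
17 | 2-(trimethylsilyl)ethyl ester of 16 | O=C1CC[C@@H]2[C@](C)(CCC=C2C(=O)OCC[Si](C)(C)C)[C@H]1CC[C@H](C)CCO[Si](C(C)(C)C)(c1ccccc1)c1ccccc1 | intermediate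
18 | 2-(trimethylsilyl)ethyl 15-(TBDPS-oxy)-18-norlabda-3,8(17)-dien-19-oate | C=C1CC[C@@H]2[C@](C)(CCC=C2C(=O)OCC[Si](C)(C)C)[C@H]1CC[C@H](C)CCO[Si](C(C)(C)C)(c1ccccc1)c1ccccc1 | intermediate
19 | lithium C4 ester enolate | C=C1CC[C@@H]2[C@](C)(CCCC2=C(O[Li])OCC[Si](C)(C)C)[C@H]1CC[C@H](C)CCO[Si](C(C)(C)C)(c1ccccc1)c1ccccc1 | intermediate
20 | 2-(trimethylsilyl)ethyl 15-(TBDPS-oxy)labd-8(17)-en-19-oate | C=C1CC[C@@H]2[C@](C)(CCC[C@]2(C)C(=O)OCC[Si](C)(C)C)[C@H]1CC[C@H](C)CCO[Si](C(C)(C)C)(c1ccccc1)c1ccccc1 | intermediate
21 | 15-hydroxylabd-8(17)-en-19-oic acid | C=C1CC[C@@H]2[C@](C)(CCC[C@]2(C)C(=O)O)[C@H]1CC[C@H](C)CCO | intermediate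
22 | 15-acetoxylabd-8(17)-en-19-oic acid | C=C1CC[C@@H]2[C@](C)(CCC[C@]2(C)C(=O)O)[C@H]1CC[C@H](C)CCOC(C)=O | target

Total step count: 14. Longest linear sequence: 13 (steps 1–3, then 5–14).

**Steps most likely to fail**

**Step 6 (cage opening).**
- What may go wrong: erosion of the silyl ether by the iodosilane, addition of HI to the butenyl alkene, or proton loss from C5 instead of a methyl group, which would erase C5.
- The fallback sets out from 10 and comes back at 13. It replaces iodide capture and E2 by acetate capture, hydrolysis and a separate syn-elimination.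
- Buffered acetolysis (BF3·OEt2, Zn(OAc)2, Ac2O) traps the C4 cation as acetate and the ketone as enol acetate, giving the enol acetate tertiary acetate F4.
- KOH in methanol frees the keto tertiary alcohol F5 and levels C9.
- The Burgess reagent, which takes an accessible methyl hydrogen, gives 13.

**Step 5 (alkylation at neopentyl C9).**
- What may go wrong: slow C–C bond formation next to the quaternary C10, so that proton transfer, O-alkylation or elimination of the iodide takes over.
- The fallback sets out from 4 and 8 and comes back at 10. It swaps the SN2 reaction for carbonyl addition.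
- Kornblum oxidation of 4 (DMSO, NaHCO3) gives (3R)-5-(TBDPS-oxy)-3-methylpentanal F1.
- Aldol addition of enolate 9 gives the β-hydroxy ketone F2.
- Mesylation and DBU elimination give the C9=C11 alkylidene ketone F3.
- 1,4-Reduction with Stryker's reagent spares the butenyl group and gives 10 as a C9 mixture that step 6 levels.

**Step 8 (allylic oxidation).**
- What may go wrong: oxidation at the ring methylene C2 or α to the C8 ketone, or stalling at the hindered alkene.
- The fallback sets out from 13 and comes back at 17. It moves the oxidation in front of the ring closure.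
- Ene-type chlorination of the isopropenyl group (NaOCl, CeCl3·7H2O) gives the allylic chloride F6.
- N-Methylmorpholine N-oxide turns it into the 2-substituted acrolein F7.
- Pinnick oxidation gives the acrylic acid F8.
- Steglich esterification gives the trimethylsilylethyl acrylate F9.
- Ring-closing metathesis with the Hoveyda–Grubbs second-generation catalyst closes C3=C4 directly as enoate 17.

**Further compounds**

F1 | step 5 | (3R)-5-(TBDPS-oxy)-3-methylpentanal | O=CC[C@H](C)CCO[Si](C(C)(C)C)(c1ccccc1)c1ccccc1
F2 | step 5 | aldol adduct of 8 and F1 (C9 and C11 as mixtures) | C[C@@]1(CCC=C)C(C(O)C[C@H](C)CCO[Si](C(C)(C)C)(c3ccccc3)c3ccccc3)C(=O)[C@@H]2C[C@H]1C2(C)C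
F3 | step 5 | C9=C11 alkylidene pinanone (E/Z not relevant) | C[C@@]1(CCC=C)C(=CC[C@H](C)CCO[Si](C(C)(C)C)(c3ccccc3)c3ccccc3)C(=O)[C@@H]2C[C@H]1C2(C)C
F4 | step 6 | ring-opened enol acetate with tertiary acetate at C4 | CC(=O)OC1=CC[C@@H](C(C)(C)OC(C)=O)[C@](C)(CCC=C)[C@@H]1CC[C@H](C)CCO[Si](C(C)(C)C)(c1ccccc1)c1ccccc1
F5 | step 6 | ring-B ketone with 2-hydroxypropan-2-yl group at C5 | O=C1CC[C@@H](C(C)(C)O)[C@](C)(CCC=C)[C@H]1CC[C@H](C)CCO[Si](C(C)(C)C)(c1ccccc1)c1ccccc1
F6 | step 8 | ring-B ketone with 3-chloroprop-1-en-2-yl group at C5 | O=C1CC[C@@H](C(=C)CCl)[C@](C)(CCC=C)[C@H]1CC[C@H](C)CCO[Si](C(C)(C)C)(c1ccccc1)c1ccccc1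
F7 | step 8 | ring-B ketone with 1-formylvinyl group at C5 | O=C1CC[C@@H](C(=C)C=O)[C@](C)(CCC=C)[C@H]1CC[C@H](C)CCO[Si](C(C)(C)C)(c1ccccc1)c1ccccc1
F8 | step 8 | ring-B ketone with 1-carboxyvinyl group at C5 | O=C1CC[C@@H](C(=C)C(=O)O)[C@](C)(CCC=C)[C@H]1CC[C@H](C)CCO[Si](C(C)(C)C)(c1ccccc1)c1ccccc1
F9 | step 8 | 2-(trimethylsilyl)ethyl ester of F8 | O=C1CC[C@@H](C(=C)C(=O)OCC[Si](C)(C)C)[C@](C)(CCC=C)[C@H]1CC[C@H](C)CCO[Si](C(C)(C)C)(c1ccccc1)c1ccccc1
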